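**Plan** (ring atoms numbered as in cyclohex-2-en-1-one: C1 = C=O, C2=C3, C4 = CHOH, C5 = C(OH)(chain), C6 = CH2; C1' = first chain carbon)
Retrosynthesis: the C2=C3 double bond and the free C4 hydroxyl are first returned to a C3,C4-acetonide on a saturated ketone (β-alkoxy ketone). The ring is then cut at C5–C6, because the C1 ketone and the C5 tertiary carbinol stand 1,3 on the six-membered ring (β-hydroxy ketone, aldol retron). The open 1,5-diketone is cut at C5–C1' (chain Grignard reagent), and its C1/C6 methyl ketone is traced to a terminal alkyne.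
Forward: the Z-configured C17 bromide is made from dec-1-yne and 1,7-dibromoheptane; 2-deoxy-L-ribose supplies C1–C5; C6 enters as an alkyne carbon; the chain is joined at C5; the alkyne is hydrated. The six-membered carbocycle, the only ring of the skeleton, is closed last by the C5–C6 aldol addition, and the temporary acetonide ring then leaves as acetone.
Stereochemistry: C4 is C4 of the sugar; C5 is set in the ring closure by a lithium chelate relayed from C4; the sugar C3 oxygen is spent as the leaving group; the Z-alkene comes from semi-hydrogenation.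

Key step: step 9

Remark: the SMILES is read as (4R,5S), which places the two hydroxyl groups cis on the ring; commercial 2-deoxy-L-ribose carries the matching configuration at its C4.

Step 1
Reactants: 1 dec-1-yne; 2 1,7-dibromoheptane
Product: 4 1-bromoheptadec-8-yne, via lithium dec-1-ynide 3 (not isolated)
Conditions: n-BuLi, THF, −78 to 0 °C; then 2 (3 equiv), DMPU, 0 °C to rt
Reagents that add atoms: none
Why: SN2 alkylation of a lithium acetylide at a primary bromide (acetylide alkylation); the excess of 2 should hold the reaction at mono-substitution.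

Step 2
Reactants: 4 1-bromoheptadec-8-yne
Product: 5 (8Z)-1-bromoheptadec-8-ene
Conditions: H2 (1 atm), Pd/CaCO3 poisoned with Pb(OAc)2, quinoline, hexane, rt
Reagents that add atoms: none
Why: Lindlar semi-hydrogenation delivers both hydrogens to one face of the alkyne on the poisoned palladium surface and should stop at the alkene, which sets the Z geometry of the chain.

Step 3
Reactants: 6 2-deoxy-L-ribose
Product: 7 2-deoxy-3,4-O-isopropylidene-L-erythro-pentopyranose (lactol, anomeric mixture)
Conditions: 2-methoxypropene, PPTS (cat.), EtOAc, 0 °C to rt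
Reagents that add atoms: 2-methoxypropene, COC(C)=C
Why: acid-catalysed acetonide formation with an enol ether traps the cis-3,4-diol of the pyranose form, as is established for the D enantiomer; no stereocenter is touched.

Step 4
Reactants: 7 2-deoxy-3,4-O-isopropylidene-L-erythro-pentopyranose
Product: 8 [(4S,5R)-2,2-dimethyl-5-(prop-2-yn-1-yl)-1,3-dioxolan-4-yl]methanol
Conditions: dimethyl (1-diazo-2-oxopropyl)phosphonate, K2CO3, MeOH, 0 °C to rt
Reagents that add atoms: dimethyl (1-diazo-2-oxopropyl)phosphonate, CC(=O)C(=[N+]=[N-])P(=O)(OC)OC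
Why: Seyferth–Gilbert homologation in the Ohira–Bestmann variant turns the aldehyde carbon of the ring-opened lactol into a terminal alkyne with one added carbon (the later C6), under conditions mild enough to spare the acetonide and both stereocenters.

Step 5
Reactants: 8 [(4S,5R)-2,2-dimethyl-5-(prop-2-yn-1-yl)-1,3-dioxolan-4-yl]methanol
Product: 9 (4R,5R)-2,2-dimethyl-5-(prop-2-yn-1-yl)-1,3-dioxolane-4-carbaldehyde
Conditions: Dess–Martin periodinane, CH2Cl2, 0 °C to rt
Reagents that add atoms: none
Why: Dess–Martin oxidation of the primary alcohol is near-neutral, so the stereocenter next to the new formyl group should keep its cis relation to the propargyl arm; the aldehyde is used at once.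

Step 6
Reactants: 9 (4R,5R)-2,2-dimethyl-5-(prop-2-yn-1-yl)-1,3-dioxolane-4-carbaldehyde; 5 (8Z)-1-bromoheptadec-8-ene
Product: 11 (9Z)-1-[(4S,5R)-2,2-dimethyl-5-(prop-2-yn-1-yl)-1,3-dioxolan-4-yl]octadec-9-en-1-ol (both epimers at the new carbinol carbon), via (8Z)-heptadec-8-enylmagnesium bromide 10 (not isolated)
Conditions: 5 (1.3 equiv), Mg, THF, rt; then 9, THF, −78 °C
Reagents that add atoms: none
Why: Grignard addition of a primary alkylmagnesium bromide to the aldehyde joins the C17 chain at C5; the new carbinol center is not controlled and need not be, since step 7 oxidises it.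

Step 7
Reactants: 11 (9Z)-1-[(4S,5R)-2,2-dimethyl-5-(prop-2-yn-1-yl)-1,3-dioxolan-4-yl]octadec-9-en-1-ol
Product: 12 (9Z)-1-[(4R,5R)-2,2-dimethyl-5-(prop-2-yn-1-yl)-1,3-dioxolan-4-yl]octadec-9-en-1-one
Conditions: Dess–Martin periodinane, CH2Cl2, rt
Reagents that add atoms: none
Why: Dess–Martin oxidation of the secondary alcohol gives the α-alkoxy ketone without base, so C4 should not epimerise and both carbinol epimers converge on one ketone.

Step 8
Reactants: 12 (9Z)-1-[(4R,5R)-2,2-dimethyl-5-(prop-2-yn-1-yl)-1,3-dioxolan-4-yl]octadec-9-en-1-one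
Product: 13 (9Z)-1-[(4R,5R)-2,2-dimethyl-5-(2-oxopropyl)-1,3-dioxolan-4-yl]octadec-9-en-1-one
Conditions: Ph3PAuNTf2 (2 mol%), H2O, 1,4-dioxane, 50 °C
Reagents that add atoms: water, O
Why: gold-catalysed Markovnikov hydration of the terminal alkyne gives the methyl ketone; the π-acid activates the alkyne and not the chain alkene, and the neutral medium leaves the β-alkoxy ketone intact.

Step 9
Reactants: 13 (9Z)-1-[(4R,5R)-2,2-dimethyl-5-(2-oxopropyl)-1,3-dioxolan-4-yl]octadec-9-en-1-one
Product: 15 3,4-O-isopropylidene acetal of (3R,4R,5S)-5-[(8Z)-heptadec-8-en-1-yl]-3,4,5-trihydroxycyclohexan-1-one, via C6 lithium enolate 14 (not isolated)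
Conditions: LiHMDS (1.05 equiv), THF, −78 °C; then AcOH, −78 °C
Reagents that add atoms: none
Why: LiHMDS removes a proton of the C6 methyl group (the least hindered α-position, as in the kinetic enolisation of β-alkoxy methyl ketones) and lithium enolate 14 adds to the C5 ketone carbonyl; the closest known reaction type is the intramolecular aldol addition of carbohydrate-derived 2,6-diketones to hydroxylated cyclohexanones. The six-membered carbocycle closes in the 6-(enolexo)-exo-trig mode by forming C5–C6, cis-fused to the dioxolane. The new stereocenter C5 is controlled by C4: in a chair-like transition state lithium bridges the enolate oxygen, the C5 carbonyl oxygen and the two dioxolane oxygens on one face, so that the carbonyl oxygen stands axial and syn to the C4–O bond while the heptadecenyl chain is equatorial, which should give the 5S carbinol with its hydroxyl cis to O4. The step needs regioselective enolisation at C6 (not at C2, whose enolate would expel the C3 oxygen, and not at the α-methylene of the long-chain ketone); the preference of the bulky amide for the methyl group at −78 °C and the branched, less basic α-alkoxy ketone should secure this. It also needs C4 to keep its configuration, which the hindered tertiary C4–H next to the acetal should secure under these non-equilibrating conditions. The acidic quench at −78 °C prevents retro-aldol cleavage and early loss of the acetonide.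

Step 10
Reactants: 15 3,4-O-isopropylidene acetal of (3R,4R,5S)-5-[(8Z)-heptadec-8-en-1-yl]-3,4,5-trihydroxycyclohexan-1-one
Product: 17 (4R,5S)-5-[(8Z)-heptadec-8-en-1-yl]-4,5-dihydroxycyclohex-2-en-1-one (CNP0223277.1), via O4 hemiketal 16 (not isolated)
Conditions: DBU (1.1 equiv), CH2Cl2, 0 °C
Reagents that add atoms: none
Why: E1cB β-elimination of the C3 acetal oxygen from the C1 ketone (the known conversion of acetonide-protected 3,4-dihydroxycyclohexanones into 4-hydroxycyclohex-2-enones) forms the C2=C3 double bond, and hemiketal 16 left on O4 loses acetone, so enone and free C4 hydroxyl appear together while C4 and C5 are untouched.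

**Compound list**
1 | dec-1-yne | CCCCCCCCC#C | starting material
2 | 1,7-dibromoheptane | BrCCCCCCCBr | starting material
3 | lithium dec-1-yn-1-ide (formed in the flask, not isolated) | CCCCCCCCC#C[Li] | intermediate
4 | 1-bromoheptadec-8-yne | CCCCCCCCC#CCCCCCCCBr | intermediate
5 | (8Z)-1-bromoheptadec-8-ene | CCCCCCCC/C=C\CCCCCCCBr | intermediate
6 | 2-deoxy-L-ribose (2-deoxy-L-erythro-pentose, (3R,4S)-3,4,5-trihydroxypentanal, drawn open-chain) | O=CC[C@@H](O)[C@@H](O)CO | starting material
7 | 2-deoxy-3,4-O-isopropylidene-L-erythro-pentopyranose (pyranose lactol of 6 with the acetonide on O3 and O4, anomeric mixture) | OC1C[C@H]2OC(C)(C)O[C@H]2CO1 | intermediate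
8 | [(4S,5R)-2,2-dimethyl-5-(prop-2-yn-1-yl)-1,3-dioxolan-4-yl]methanol | C#CC[C@H]1OC(C)(C)O[C@H]1CO | intermediate
9 | (4R,5R)-2,2-dimethyl-5-(prop-2-yn-1-yl)-1,3-dioxolane-4-carbaldehyde | C#CC[C@H]1OC(C)(C)O[C@H]1C=O | intermediate
10 | (8Z)-heptadec-8-en-1-ylmagnesium bromide (formed in the flask, not isolated) | CCCCCCCC/C=C\CCCCCCC[Mg]Br | intermediate
11 | (9Z)-1-[(4S,5R)-2,2-dimethyl-5-(prop-2-yn-1-yl)-1,3-dioxolan-4-yl]octadec-9-en-1-ol (both epimers at C1 of the chain) | C#CC[C@H]1OC(C)(C)O[C@H]1C(O)CCCCCCC/C=C\CCCCCCCC | intermediate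
12 | (9Z)-1-[(4R,5R)-2,2-dimethyl-5-(prop-2-yn-1-yl)-1,3-dioxolan-4-yl]octadec-9-en-1-one | C#CC[C@H]1OC(C)(C)O[C@H]1C(=O)CCCCCCC/C=C\CCCCCCCC | intermediate
13 | (9Z)-1-[(4R,5R)-2,2-dimethyl-5-(2-oxopropyl)-1,3-dioxolan-4-yl]octadec-9-en-1-one | CC(=O)C[C@H]1OC(C)(C)O[C@H]1C(=O)CCCCCCC/C=C\CCCCCCCC | intermediate
14 | lithium 3-{(4R,5R)-2,2-dimethyl-5-[(9Z)-octadec-9-enoyl]-1,3-dioxolan-4-yl}prop-1-en-2-olate (C6 enolate of 13, not isolated) | C=C(O[Li])C[C@H]1OC(C)(C)O[C@H]1C(=O)CCCCCCC/C=C\CCCCCCCC | intermediate
15 | 3,4-O-isopropylidene acetal of (3R,4R,5S)-5-[(8Z)-heptadec-8-en-1-yl]-3,4,5-trihydroxycyclohexan-1-one; (3aR,7S,7aR)-7-[(8Z)-heptadec-8-en-1-yl]-7-hydroxy-2,2-dimethylhexahydro-1,3-benzodioxol-5-one; all three oxygens on one face | O=C1C[C@H]2OC(C)(C)O[C@H]2[C@](O)(CCCCCCC/C=C\CCCCCCCC)C1 | intermediate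
16 | (4R,5S)-5-[(8Z)-heptadec-8-en-1-yl]-5-hydroxy-4-[(2-hydroxypropan-2-yl)oxy]cyclohex-2-en-1-one (hemiketal, not isolated) | CC(C)(O)O[C@@H]1C=CC(=O)C[C@@]1(O)CCCCCCC/C=C\CCCCCCCC | intermediate
17 | (4R,5S)-5-[(8Z)-heptadec-8-en-1-yl]-4,5-dihydroxycyclohex-2-en-1-one (CNP0223277.1) | CCCCCCCC/C=C\CCCCCCC[C@]1(O)CC(=O)C=C[C@H]1O | target

**Step count:** 10 steps in total.
**Longest linear sequence:** 8 steps (steps 3 to 10, from 6); the chain branch (steps 1 and 2) joins at step 6.

**Steps most likely to fail**

Step 9. Enolisation may not be selective: deprotonation at C2 would be followed by loss of the C3 oxygen before the ring can close, and deprotonation at the α-methylene of the long-chain ketone would lead to closure onto C1. The lithium chelate may also be too weak, so that attack occurs on the other face of the C5 carbonyl. The fallback sets out from 12 and comes back at 15. It replaces deprotonation by a nucleophile that can only sit at C6. The terminal alkyne of 12 would be brominated (N-bromosuccinimide, AgNO3 cat., acetone) to the bromoalkyne (9Z)-1-[(4R,5R)-5-(3-bromoprop-2-yn-1-yl)-2,2-dimethyl-1,3-dioxolan-4-yl]octadec-9-en-1-one F1. Gold-catalysed hydration (Ph3PAuNTf2, wet 1,2-dichloroethane) would give the α-bromomethyl ketone (9Z)-1-[(4R,5R)-5-(3-bromo-2-oxopropyl)-2,2-dimethyl-1,3-dioxolan-4-yl]octadec-9-en-1-one F2. SmI2 (2 equiv, THF, −78 °C) would then reduce the C–Br bond to a samarium enolate at C6, which should close the ring in a Reformatsky-type aldol addition through the same oxygen chelate and give 15.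

Step 10. Under base the β-hydroxy enone may open by retro-aldol cleavage or lose the tertiary hydroxyl and drift toward the aromatic level. The fallback sets out from 15 and comes back at 17. It couples the elimination with capping of both hydroxyl groups under Lewis-acid conditions. TMSOTf (3.5 equiv) and Et3N in CH2Cl2 at −40 to 0 °C should silylate the tertiary alcohol, form the silyl enol ether toward C2 and open the acetonide at C3, giving (4R,5S)-5-[(8Z)-heptadec-8-en-1-yl]-4,5-bis[(trimethylsilyl)oxy]cyclohex-2-en-1-one F3. Citric acid in MeOH at 0 °C would then remove both silyl groups and give 17 without exposure of the free diol to base.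

Step 6 (together with step 5). Aldehyde 9 may epimerise at the ring carbon next to the formyl group (cis- to trans-dioxolane) before or during the addition, and part of the Grignard reagent may be consumed by the acetylenic C–H. The fallback sets out from 8 and comes back at 12, so that 9 and 11 are bypassed. Alcohol 8 would be oxidised (TEMPO cat., PhI(OAc)2, MeCN/H2O) to (4R,5R)-2,2-dimethyl-5-(prop-2-yn-1-yl)-1,3-dioxolane-4-carboxylic acid F4. Activation with 1,1'-carbonyldiimidazole and reaction with N,O-dimethylhydroxylamine hydrochloride would give the Weinreb amide (4R,5R)-N-methoxy-N,2,2-trimethyl-5-(prop-2-yn-1-yl)-1,3-dioxolane-4-carboxamide F5. Acyl substitution with 10 (THF, 0 °C) should then give ketone 12 directly through the stable magnesium chelate.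

**Further compounds**
F1 | step 9 | (9Z)-1-[(4R,5R)-5-(3-bromoprop-2-yn-1-yl)-2,2-dimethyl-1,3-dioxolan-4-yl]octadec-9-en-1-one | BrC#CC[C@H]1OC(C)(C)O[C@H]1C(=O)CCCCCCC/C=C\CCCCCCCC
F2 | step 9 | (9Z)-1-[(4R,5R)-5-(3-bromo-2-oxopropyl)-2,2-dimethyl-1,3-dioxolan-4-yl]octadec-9-en-1-one | BrCC(=O)C[C@H]1OC(C)(C)O[C@H]1C(=O)CCCCCCC/C=C\CCCCCCCC
F3 | step 10 | (4R,5S)-5-[(8Z)-heptadec-8-en-1-yl]-4,5-bis[(trimethylsilyl)oxy]cyclohex-2-en-1-one | CCCCCCCC/C=C\CCCCCCC[C@]1(O[Si](C)(C)C)CC(=O)C=C[C@H]1O[Si](C)(C)C
F4 | step 6 | (4R,5R)-2,2-dimethyl-5-(prop-2-yn-1-yl)-1,3-dioxolane-4-carboxylic acid | C#CC[C@H]1OC(C)(C)O[C@H]1C(O)=O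
F5 | step 6 | (4R,5R)-N-methoxy-N,2,2-trimethyl-5-(prop-2-yn-1-yl)-1,3-dioxolane-4-carboxamide | C#CC[C@H]1OC(C)(C)O[C@H]1C(=O)N(C)OC
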